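All runs were generated by integration from invented constants; the scatter is artificial.

Racemization swaps hands, so it leaves the pool, left- plus right-handed substrate, unchanged, and you can follow the pool whatever the catalyst does: it falls by what partner takes.

| flask | left-handed substrate | right-handed substrate | partner | racemization catalyst | remark | time |
|---|---|---|---|---|---|---|
| noon | 20 mM | 20 mM | 2.2 equiv | 0.25 mol% | run made earlier |  |
| midnight | 20 mM | 20 mM | 2.2 equiv | 1 mol% | run made earlier |  |
| spring | 20 mM | 20 mM | 4.4 equiv | 0.5 mol% | run made earlier |  |
| flask | 20 mM | 20 mM | 2.20 equiv | 0.5 mol% |  | 4.0 min |

| run | time / min | left-handed product / % | right-handed substrate / % |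
|---|---|---|---|
| noon | 0.417 | 9 | 50 |
| noon | 0.667 | 14 | 46 |
| noon | 1.33 | 25 | 44 |
| noon | 2.50 | 35 | 38 |
| noon | 5.00 | 52 | 28 |
| midnight | 0.417 | 9 | 45 |
| midnight | 1.33 | 24 | 42 |
| midnight | 2.00 | 33 | 35 |
| midnight | 3.00 | 41 | 31 |
| midnight | 5.00 | 56 | 19 |
| spring | 0.417 | 19 | 48 |
| spring | 0.667 | 28 | 44 |
| spring | 1.33 | 41 | 36 |
| spring | 2.50 | 56 | 28 |
| spring | 5.00 | 81 | 14 |

(each reading ± 1.5 percentage points)
- partner is single-handed; left-handed substrate and right-handed substrate are mirror images of each other, charged as a racemate, each of them at the stated concentration
- the numbers in the tables scatter by 1.5 percentage points (one standard deviation)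
- the handed part of partner does not stay in what it makes, so the products of the two hands are mirror images too
1. amount of left-handed product at 4.0 min, in percent of the left-handed substrate and right-handed substrate together charged
2. amount of right-handed substrate at 4.0 min, in percent of the left-handed substrate and right-handed substrate together charged

While the hands stay level, left-handed substrate is half the pool, so the pool drains at half the pseudo-first-order capture constant of left-handed substrate. Take that half, at charged [partner], as the pool constant, and reach it two ways.

Noon and midnight each read 9% of left-handed product at 0.417 min, with the catalyst at 0.25 mol% and 1 mol%, so for the first way I neglect refill by racemization over that time, although capture has already parted the hands, and let left-handed substrate fall from its charged half; this reading carries the scatter of 1.5 percentage points: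

pool constant = 0.238 min⁻¹
pool half-life = 2.91 min, the time in which level hands at charged [partner] halve the pool

The second way takes the late fall of the pool, divided by the mean share of partner left:

midnight: 0.234 min⁻¹
noon: 0.187 min⁻¹

Midnight agrees with the first way. The noon value is lower, and it is the one that cheats: by difference, left-handed substrate there reads 20.0% against 28% of right-handed substrate at 5.00 min, so its hands are not level.

My own reckoning integrates the pool constant against falling partner, at 1.10 partner per pool substrate, with level hands:

left-handed product = 49.9%
right-handed substrate = 25.1%

The forecast differs, with 47.5% and 28%, reading between noon and midnight: “The midpoint, nudged slightly toward midnight”.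

    left-handed substrate + racemization catalyst ⇌ right-handed substrate + racemization catalyst, rate k1*[racemization catalyst]*[left-handed substrate] forward; the back reaction follows from the equilibrium constant (k = 140 M⁻¹ s⁻¹)
    partner → decomposition product (k = 3.80 × 10⁻⁵ s⁻¹)
    partner + left-handed substrate → left-handed product (k = 0.200 M⁻¹ s⁻¹)
    partner + right-handed substrate → right-handed product (k = 0.00390 M⁻¹ s⁻¹)

The flask gives 49.2% and 27.0%, the forecast within tolerance on both. That midpoint belongs to one partner charge: at 1.89 equiv instead of 2.20 equiv, the left-handed product has moved 5 points. In the flask, the relaxation half-life of 0.413 min is shorter than the pool half-life of 2.91 min, and at 4.00 min the hands stand at 22.6% left and 27.0% right. With the catalyst at 0.12 mol%, relaxation stretches to 1.72 min, and that neighbour flask holds 35.7% of right-handed substrate at 4.00 min, twice its 18.2% of left-handed substrate.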